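**Plan**

- Cuts, in order: (i) the lactone Cα–CH2 bond to the dihydrobenzofuran (enolate alkylation), giving benzylic bromide 15 (fragment 1) and the (4S)-β-benzyl-γ-butyrolactone 32 (fragment 2); (ii) in fragment 2 the bond between the carbinol carbon (C7) and the CH(CH2OH) carbon (C8) of the 1,3-diol (anti-aldol), and the lactone ring (Stobbe half-ester); (iii) in fragment 1 the dihydrofuran ring itself.
- The dihydrofuran ring O1–C2–C3–C3a–C7a is not closed by cyclisation. It comes from the six-membered pyranone ring O1–C2–C3–C4–C4a–C8a of a (2R)-flavanone by oxidative ring contraction: aryl carbon C4a shifts from C4 to C3, and the C4 carbonyl carbon leaves the ring as the ester that becomes the C3 hydroxymethyl group.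
- What makes this possible: C3 of the target ring carries exactly one exocyclic carbon, C3a is an aryl carbon that can bridge C4 and C3, and the C2 aryl group is already in place on the flavanone.
- Forward order: chromone 4 → flavanone 7 → ring-contracted ester 9 → bromide 15; 5-bromovanillin 16 → lactone 22 → arylacetyl imide 27 → diol 31 → 32; union 32 + 15 → 34; fluoride, then hydrogenolysis.
- Stereochemistry: flavanone C2 by rhodium-catalysed asymmetric arylation; dihydrobenzofuran C3 by the stereospecific 1,2-shift (trans); lactone C4 by asymmetric hydrogenation; C7/C8 by an auxiliary-controlled anti-aldol; lactone C3 by trans-selective alkylation.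

Key step: step 5

Remark: CIP analysis of the SMILES gives (3S,4S) for the lactone, (2R,3S) (trans) for the dihydrobenzofuran and (1S,2S) (anti-aldol relationship) for the diol chain; the sense of induction in steps 4, 12 and 17 is assigned from the accepted models, not recalled from a specific case, and the antipodal ligand or auxiliary is the remedy if the first intermediate shows the opposite sense.

**Fragment 1 (steps 1–9)**

Step 1
Reactants: 1 1-(2-hydroxy-3-methoxyphenyl)ethan-1-one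
Product: 2 1-(5-bromo-2-hydroxy-3-methoxyphenyl)ethan-1-one
Conditions: NBS (1.05 equiv), MeCN, 0 °C → rt
Reagents that add atoms: N-bromosuccinimide, O=C1CCC(=O)N1Br
Why: Electrophilic aromatic bromination; the phenol directs para (both ortho positions are occupied) and the acetyl group directs meta, both to C5.

Step 2
Reactants: 2 1-(5-bromo-2-hydroxy-3-methoxyphenyl)ethan-1-one
Product: 4 6-bromo-8-methoxy-4H-chromen-4-one, via enaminone 3 (not isolated)
Conditions: Me2NCH(OMe)2, toluene, 100 °C; then conc. HCl, CH2Cl2, 40 °C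
Reagents that add atoms: N,N-dimethylformamide dimethyl acetal, COC(OC)N(C)C
Why: Standard chromone synthesis: condensation of the methyl ketone with the amide acetal gives the enaminone, and acid promotes conjugate addition of the phenol with loss of dimethylamine; no stereocentre is formed.

Step 3
Reactants: 5 2-methoxy-4-(4,4,5,5-tetramethyl-1,3,2-dioxaborolan-2-yl)phenol
Product: 6 2-methoxy-4-(4,4,5,5-tetramethyl-1,3,2-dioxaborolan-2-yl)phenyl pivalate
Conditions: t-BuCOCl, Et3N, DMAP (cat.), CH2Cl2, 0 °C → rt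
Reagents that add atoms: pivaloyl chloride, CC(C)(C)C(=O)Cl
Why: Phenol acylation; the pivalate makes the future C2 aryl ring electron-poor for step 5 and is removed without an extra operation in step 6.

Step 4
Reactants: 4 6-bromo-8-methoxy-4H-chromen-4-one; 6 2-methoxy-4-(4,4,5,5-tetramethyl-1,3,2-dioxaborolan-2-yl)phenyl pivalate
Product: 7 (2R)-6-bromo-8-methoxy-2-[3-methoxy-4-(pivaloyloxy)phenyl]chroman-4-one
Conditions: [Rh(OH)(cod)]2 (2.5 mol%), (R)-MeO-F12-BIPHEP (5.5 mol%), 6 (2 equiv), toluene/H2O 10:1, 50 °C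
Reagents that add atoms: none
Why: Rhodium-catalysed asymmetric 1,4-addition of an arylboron reagent to a chromone (Hayashi–Miyaura type), in which the aryl–rhodium species adds to C2 on the enone face selected by the (R)-biaryl bisphosphine (assigned R by mapping the (S)-ligand to (S)-3-arylcycloalkanone correlation onto the chromone); the base-free medium avoids ring opening of the flavanone and the aryl bromide is inert to monovalent rhodium.

Step 5
Reactants: 7 (2R)-6-bromo-8-methoxy-2-[3-methoxy-4-(pivaloyloxy)phenyl]chroman-4-one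
Product: 9 methyl (2R,3R)-5-bromo-7-methoxy-2-[3-methoxy-4-(pivaloyloxy)phenyl]-2,3-dihydro-1-benzofuran-3-carboxylate, via enol ether 8 (not isolated)
Conditions: PhI(OAc)2 (1.2 equiv), conc. H2SO4 (0.5 equiv), HC(OMe)3, 0 °C → rt; aq. NaHCO3
Reagents that add atoms: trimethyl orthoformate, COC(OC)OC
Why: Acid and orthoformate turn the C4 ketone into the methyl enol ether 8 (in equilibrium with the dimethyl ketal), which is attacked at C3 by the trivalent iodine electrophile on the face anti to the C2 aryl group, and methanol capture gives a 4,4-dimethoxy-3-(phenyliodanyl)chroman whose equatorial C3–I bond is antiperiplanar to the C4–C4a bond. Loss of iodobenzene is assisted by a 1,2-shift of aryl carbon C4a from C4 to C3 through a bridged phenonium-type transition state, the charge ending on the dimethoxycarbenium carbon C4, which collapses to the methyl ester. The closest known reaction type is the oxidative ring contraction of flavanones to methyl trans-2-aryl-2,3-dihydrobenzofuran-3-carboxylates with PhI(OAc)2 or Tl(NO3)3 in trimethyl orthoformate. The five-membered ring O1–C2–C3–C3a–C7a is closed by this suprafacial 1,2-aryl shift (ipso attack of C4a on C3 in a 3-exo sense, then opening of the bridge on the C4 side), not by a new C–O bond, so the pyranone shrinks from six to five atoms. C2 is untouched and keeps the R configuration of 7, while C3 is set by inversion at the carbon that carried iodine, which places the ester trans to the C2 aryl group, also the thermodynamically preferred arrangement. The step needs migration of C4a in preference to migration of the C2 aryl group (isoflavone pathway) and to loss of H-2 (flavone pathway); the ketal oxygens stabilise the cation left by the C4a shift, and the pivalate makes the C2 aryl ring a poor migrating group and protects it from oxidation.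

Step 6
Reactants: 9 methyl (2R,3R)-5-bromo-7-methoxy-2-[3-methoxy-4-(pivaloyloxy)phenyl]-2,3-dihydro-1-benzofuran-3-carboxylate
Product: 10 4-[(2R,3S)-5-bromo-3-(hydroxymethyl)-7-methoxy-2,3-dihydro-1-benzofuran-2-yl]-2-methoxyphenol
Conditions: i-Bu2AlH (6 equiv), CH2Cl2, −78 → 0 °C; aq. potassium sodium tartrate
Reagents that add atoms: none
Why: Hydride reduction of the methyl ester to the primary alcohol and reductive cleavage of the aryl pivalate in one operation; the non-basic reagent avoids C3 epimerisation and E1cB opening of the dihydrofuran, and the aryl bromide is untouched (the C3 descriptor changes by priority only).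

Step 7
Reactants: 10 4-[(2R,3S)-5-bromo-3-(hydroxymethyl)-7-methoxy-2,3-dihydro-1-benzofuran-2-yl]-2-methoxyphenol
Product: 11 (2R,3S)-5-bromo-7-methoxy-2-{3-methoxy-4-[(triisopropylsilyl)oxy]phenyl}-3-{[(triisopropylsilyl)oxy]methyl}-2,3-dihydro-1-benzofuran
Conditions: i-Pr3SiCl (2.5 equiv), imidazole, DMAP (cat.), DMF, rt
Reagents that add atoms: chlorotriisopropylsilane, CC(C)[Si](Cl)(C(C)C)C(C)C
Why: Silylation of the phenol and the primary alcohol; triisopropylsilyl ethers withstand butyllithium, borohydride and amide base and leave with fluoride at the end.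

Step 8
Reactants: 11 (2R,3S)-5-bromo-7-methoxy-2-{3-methoxy-4-[(triisopropylsilyl)oxy]phenyl}-3-{[(triisopropylsilyl)oxy]methyl}-2,3-dihydro-1-benzofuran
Product: 14 [(2R,3S)-7-methoxy-2-{3-methoxy-4-[(triisopropylsilyl)oxy]phenyl}-3-{[(triisopropylsilyl)oxy]methyl}-2,3-dihydro-1-benzofuran-5-yl]methanol, via aryllithium 12 (not isolated), via aldehyde 13 (not isolated)
Conditions: n-BuLi (1.1 equiv), THF, −78 °C; DMF, −78 → 0 °C; then MeOH, NaBH4, 0 °C; aq. NH4Cl
Reagents that add atoms: N,N-dimethylformamide, CN(C)C=O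
Why: Bromine–lithium exchange (faster than any deprotonation at −78 °C), formylation of the aryllithium with DMF and borohydride reduction of the released aldehyde in the same flask.

Step 9
Reactants: 14 [(2R,3S)-7-methoxy-2-{3-methoxy-4-[(triisopropylsilyl)oxy]phenyl}-3-{[(triisopropylsilyl)oxy]methyl}-2,3-dihydro-1-benzofuran-5-yl]methanol
Product: 15 (2R,3S)-5-(bromomethyl)-7-methoxy-2-{3-methoxy-4-[(triisopropylsilyl)oxy]phenyl}-3-{[(triisopropylsilyl)oxy]methyl}-2,3-dihydro-1-benzofuran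
Conditions: CBr4, PPh3, CH2Cl2, 0 °C; used at once
Reagents that add atoms: tetrabromomethane, BrC(Br)(Br)Br
Why: Appel bromination under neutral conditions, which spares the silyl ethers and the benzylic ether of the dihydrofuran; the electron-rich benzylic bromide is not stored.

**Fragment 2 (steps 10–19)**

Step 10
Reactants: 16 3-bromo-4-hydroxy-5-methoxybenzaldehyde
Product: 17 4-(benzyloxy)-3-bromo-5-methoxybenzaldehyde
Conditions: BnBr, K2CO3, DMF, 50 °C
Reagents that add atoms: benzyl bromide, BrCc1ccccc1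
Why: Williamson etherification of the phenol; the benzyl ether survives every later step up to the final hydrogenolysis.

Step 11
Reactants: 17 4-(benzyloxy)-3-bromo-5-methoxybenzaldehyde; 18 dimethyl succinate
Product: 19 (3E)-4-[4-(benzyloxy)-3-bromo-5-methoxyphenyl]-3-(methoxycarbonyl)but-3-enoic acid
Conditions: NaOMe (2.2 equiv), MeOH, reflux; then aq. HCl
Reagents that add atoms: none
Why: Stobbe condensation: aldol addition, lactonisation to the paraconate and E1cB ring opening give the arylidene half-ester, mainly as the E isomer.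

Step 12
Reactants: 19 (3E)-4-[4-(benzyloxy)-3-bromo-5-methoxyphenyl]-3-(methoxycarbonyl)but-3-enoic acid
Product: 20 (3S)-4-[4-(benzyloxy)-3-bromo-5-methoxyphenyl]-3-(methoxycarbonyl)butanoic acid
Conditions: [Rh(cod)((R,R)-Et-DuPhos)]BF4 (0.5 mol%), NaOMe (10 mol%), H2 (5 atm), MeOH, rt
Reagents that add atoms: none
Why: Rhodium–bisphospholane asymmetric hydrogenation of a Stobbe half-ester, in which carboxylate and alkene chelate the metal as an enamide does and hydrogen is delivered to one face (the (R,R) ligand is assigned to the 3S acid by that analogy); aryl bromide and benzyl ether are inert to the homogeneous catalyst.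

Step 13
Reactants: 20 (3S)-4-[4-(benzyloxy)-3-bromo-5-methoxyphenyl]-3-(methoxycarbonyl)butanoic acid
Product: 22 (4S)-4-{[4-(benzyloxy)-3-bromo-5-methoxyphenyl]methyl}oxolan-2-one, via hydroxy acid 21 (not isolated)
Conditions: LiOH·H2O (1.0 equiv), MeOH, evaporate; LiBH4 (2.5 equiv), THF, 0 → 40 °C; then 2 M HCl, rt
Reagents that add atoms: none
Why: Lithium borohydride reduces the methyl ester but not the lithium carboxylate, and acidification closes the γ-lactone; the stereocentre is not involved.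

Step 14
Reactants: 22 (4S)-4-{[4-(benzyloxy)-3-bromo-5-methoxyphenyl]methyl}oxolan-2-one
Product: 23 tert-butyl 2-[2-(benzyloxy)-3-methoxy-5-{[(3S)-5-oxooxolan-3-yl]methyl}phenyl]acetate
Conditions: BrZnCH2CO2t-Bu (2 equiv), Pd2(dba)3 (2.5 mol%), XPhos (10 mol%), THF, 60 °C
Reagents that add atoms: (2-tert-butoxy-2-oxoethyl)zinc bromide, CC(C)(C)OC(=O)C[Zn]Br
Why: Palladium-catalysed cross-coupling of an aryl bromide with a Reformatsky reagent (Negishi-type α-arylation of an ester); the zinc enolate does not attack or deprotonate the lactone.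

Step 15
Reactants: 23 tert-butyl 2-[2-(benzyloxy)-3-methoxy-5-{[(3S)-5-oxooxolan-3-yl]methyl}phenyl]acetate
Product: 24 2-[2-(benzyloxy)-3-methoxy-5-{[(3S)-5-oxooxolan-3-yl]methyl}phenyl]acetic acid
Conditions: CF3CO2H/CH2Cl2 1:4, 0 °C → rt
Reagents that add atoms: none
Why: Acidolysis of the tert-butyl ester; the aryl benzyl ether and the lactone survive dilute trifluoroacetic acid.

Step 16
Reactants: 24 2-[2-(benzyloxy)-3-methoxy-5-{[(3S)-5-oxooxolan-3-yl]methyl}phenyl]acetic acid; 25 (4S)-4-benzyl-1,3-oxazolidin-2-one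
Product: 27 (4S)-4-benzyl-3-{2-[2-(benzyloxy)-3-methoxy-5-{[(3S)-5-oxooxolan-3-yl]methyl}phenyl]acetyl}-1,3-oxazolidin-2-one, via mixed anhydride 26 (not isolated)
Conditions: t-BuCOCl, Et3N, THF, −20 °C; then 25, LiCl, −20 °C → rt
Reagents that add atoms: none
Why: N-acylation of the oxazolidinone by the mixed pivalic anhydride under LiCl/Et3N activation; no strong base is used, so the lactone is safe.

Step 17
Reactants: 27 (4S)-4-benzyl-3-{2-[2-(benzyloxy)-3-methoxy-5-{[(3S)-5-oxooxolan-3-yl]methyl}phenyl]acetyl}-1,3-oxazolidin-2-one; 28 4-(benzyloxy)-3-methoxybenzaldehyde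
Product: 29 (4S)-4-benzyl-3-[(2R,3S)-3-[4-(benzyloxy)-3-methoxyphenyl]-2-[2-(benzyloxy)-3-methoxy-5-{[(3S)-5-oxooxolan-3-yl]methyl}phenyl]-3-[(trimethylsilyl)oxy]propanoyl]-1,3-oxazolidin-2-one
Conditions: MgCl2 (20 mol%), Et3N (2 equiv), Me3SiCl (1.5 equiv), 28 (1.3 equiv), EtOAc, rt
Reagents that add atoms: chlorotrimethylsilane, C[Si](C)(C)Cl
Why: Magnesium halide-catalysed direct anti-aldol reaction of an N-acyloxazolidinone, in which soft enolisation gives the chelated Z-magnesium enolate, the aldehyde adds on the face away from the auxiliary benzyl group through a boat-like transition state to give the (2R,3S) anti adduct, and silylation of the aldolate drives turnover and blocks retro-aldol cleavage; only the arylacetyl imide is acidic enough to enolise.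

Step 18
Reactants: 29 (4S)-4-benzyl-3-[(2R,3S)-3-[4-(benzyloxy)-3-methoxyphenyl]-2-[2-(benzyloxy)-3-methoxy-5-{[(3S)-5-oxooxolan-3-yl]methyl}phenyl]-3-[(trimethylsilyl)oxy]propanoyl]-1,3-oxazolidin-2-one
Product: 31 (4S)-4-({4-(benzyloxy)-3-[(1S,2S)-1-[4-(benzyloxy)-3-methoxyphenyl]-1,3-dihydroxypropan-2-yl]-5-methoxyphenyl}methyl)oxolan-2-one, via silyl ether alcohol 30 (not isolated)
Conditions: NaBH4 (4 equiv), THF/H2O 4:1, 0 °C; then 10% aq. citric acid, MeOH, 0 °C
Reagents that add atoms: none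
Why: Borohydride reduction of the activated imide carbonyl releases the auxiliary and gives the primary alcohol while the less electrophilic γ-lactone should survive at 0 °C, and the brief mild acid wash removes the trimethylsilyl group without ionising the benzylic carbinol.

Step 19
Reactants: 31 (4S)-4-({4-(benzyloxy)-3-[(1S,2S)-1-[4-(benzyloxy)-3-methoxyphenyl]-1,3-dihydroxypropan-2-yl]-5-methoxyphenyl}methyl)oxolan-2-one
Product: 32 (4S)-4-({4-(benzyloxy)-3-[(1S,2S)-1-[4-(benzyloxy)-3-methoxyphenyl]-1,3-bis[(tert-butyldimethylsilyl)oxy]propan-2-yl]-5-methoxyphenyl}methyl)oxolan-2-one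
Conditions: t-BuMe2SiOTf (2.5 equiv), 2,6-lutidine, CH2Cl2, −40 → 0 °C
Reagents that add atoms: tert-butyldimethylsilyl trifluoromethanesulfonate, CC(C)(C)[Si](C)(C)OS(=O)(=O)C(F)(F)F
Why: Silylation of the primary and the secondary benzylic alcohol; silyl ethers are chosen over an acetonide so that no acid is needed near the benzylic carbinol at the end.

**Union and deprotection (steps 20–22)**

Step 20
Reactants: 32 (4S)-4-({4-(benzyloxy)-3-[(1S,2S)-1-[4-(benzyloxy)-3-methoxyphenyl]-1,3-bis[(tert-butyldimethylsilyl)oxy]propan-2-yl]-5-methoxyphenyl}methyl)oxolan-2-one; 15 (2R,3S)-5-(bromomethyl)-7-methoxy-2-{3-methoxy-4-[(triisopropylsilyl)oxy]phenyl}-3-{[(triisopropylsilyl)oxy]methyl}-2,3-dihydro-1-benzofuran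
Product: 34 (3S,4S)-4-({4-(benzyloxy)-3-[(1S,2S)-1-[4-(benzyloxy)-3-methoxyphenyl]-1,3-bis[(tert-butyldimethylsilyl)oxy]propan-2-yl]-5-methoxyphenyl}methyl)-3-{[(2R,3S)-7-methoxy-2-{3-methoxy-4-[(triisopropylsilyl)oxy]phenyl}-3-{[(triisopropylsilyl)oxy]methyl}-2,3-dihydro-1-benzofuran-5-yl]methyl}oxolan-2-one, via lithium enolate 33 (not isolated)
Conditions: LiN(SiMe3)2 (1.1 equiv), THF, −78 °C; then 15 (1.2 equiv), DMPU, −78 → −40 °C
Reagents that add atoms: none
Why: Alkylation of the lithium enolate of a β-substituted γ-butyrolactone, in which the benzylic bromide approaches anti to the C4 benzyl group and gives the trans (3S,4S) lactone, also the thermodynamically preferred isomer.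

Step 21
Reactants: 34 (3S,4S)-4-({4-(benzyloxy)-3-[(1S,2S)-1-[4-(benzyloxy)-3-methoxyphenyl]-1,3-bis[(tert-butyldimethylsilyl)oxy]propan-2-yl]-5-methoxyphenyl}methyl)-3-{[(2R,3S)-7-methoxy-2-{3-methoxy-4-[(triisopropylsilyl)oxy]phenyl}-3-{[(triisopropylsilyl)oxy]methyl}-2,3-dihydro-1-benzofuran-5-yl]methyl}oxolan-2-one
Product: 35 (3S,4S)-4-({4-(benzyloxy)-3-[(1S,2S)-1-[4-(benzyloxy)-3-methoxyphenyl]-1,3-dihydroxypropan-2-yl]-5-methoxyphenyl}methyl)-3-{[(2R,3S)-2-(4-hydroxy-3-methoxyphenyl)-3-(hydroxymethyl)-7-methoxy-2,3-dihydro-1-benzofuran-5-yl]methyl}oxolan-2-one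
Conditions: Bu4NF (8 equiv), AcOH (8 equiv), THF, 0 °C → rt
Reagents that add atoms: none
Why: Fluoride cleavage of the four silyl ethers; the acetic acid buffer keeps the phenoxide from opening the dihydrofuran through a quinone methide and keeps the lactone closed.

Step 22
Reactants: 35 (3S,4S)-4-({4-(benzyloxy)-3-[(1S,2S)-1-[4-(benzyloxy)-3-methoxyphenyl]-1,3-dihydroxypropan-2-yl]-5-methoxyphenyl}methyl)-3-{[(2R,3S)-2-(4-hydroxy-3-methoxyphenyl)-3-(hydroxymethyl)-7-methoxy-2,3-dihydro-1-benzofuran-5-yl]methyl}oxolan-2-one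
Product: 36 (3S,4S)-4-({3-[(1S,2S)-1,3-dihydroxy-1-(4-hydroxy-3-methoxyphenyl)propan-2-yl]-4-hydroxy-5-methoxyphenyl}methyl)-3-{[(2R,3S)-2-(4-hydroxy-3-methoxyphenyl)-3-(hydroxymethyl)-7-methoxy-2,3-dihydro-1-benzofuran-5-yl]methyl}oxolan-2-one
Conditions: H2 (1 atm), 10% Pd/C, EtOAc/MeOH 1:1, rt, stopped after uptake of 2 equiv
Reagents that add atoms: none
Why: Neutral hydrogenolysis of the two aryl benzyl ethers; under neutral conditions at room temperature the benzylic carbinol and the benzylic C2–O bond of the dihydrofuran should be retained.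

**Compound list**

1 | 1-(2-hydroxy-3-methoxyphenyl)ethan-1-one | CC(=O)c1cccc(OC)c1O | starting material
2 | 1-(5-bromo-2-hydroxy-3-methoxyphenyl)ethan-1-one | CC(=O)c1cc(Br)cc(OC)c1O | intermediate
3 | (E)-1-(5-bromo-2-hydroxy-3-methoxyphenyl)-3-(dimethylamino)prop-2-en-1-one | CN(C)/C=C/C(=O)c1cc(Br)cc(OC)c1O | intermediate
4 | 6-bromo-8-methoxy-4H-chromen-4-one | O=c1ccoc2c(OC)cc(Br)cc12 | intermediate
5 | 2-methoxy-4-(4,4,5,5-tetramethyl-1,3,2-dioxaborolan-2-yl)phenol | COc1cc(B2OC(C)(C)C(C)(C)O2)ccc1O | starting material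
6 | 2-methoxy-4-(4,4,5,5-tetramethyl-1,3,2-dioxaborolan-2-yl)phenyl pivalate | COc1cc(B2OC(C)(C)C(C)(C)O2)ccc1OC(=O)C(C)(C)C | intermediate
7 | (2R)-6-bromo-8-methoxy-2-[3-methoxy-4-(pivaloyloxy)phenyl]chroman-4-one | O=C1C[C@H](c2ccc(OC(=O)C(C)(C)C)c(OC)c2)Oc2c(OC)cc(Br)cc21 | intermediate
8 | (2R)-6-bromo-4,8-dimethoxy-2-[3-methoxy-4-(pivaloyloxy)phenyl]-2H-chromene | COC1=C[C@H](c2ccc(OC(=O)C(C)(C)C)c(OC)c2)Oc2c(OC)cc(Br)cc21 | intermediate
9 | methyl (2R,3R)-5-bromo-7-methoxy-2-[3-methoxy-4-(pivaloyloxy)phenyl]-2,3-dihydro-1-benzofuran-3-carboxylate (trans) | Brc1cc(OC)c2c(c1)[C@@H](C(=O)OC)[C@H](c1ccc(OC(=O)C(C)(C)C)c(OC)c1)O2 | intermediate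
10 | 4-[(2R,3S)-5-bromo-3-(hydroxymethyl)-7-methoxy-2,3-dihydro-1-benzofuran-2-yl]-2-methoxyphenol | Brc1cc(OC)c2c(c1)[C@@H](CO)[C@H](c1ccc(O)c(OC)c1)O2 | intermediate
11 | (2R,3S)-5-bromo-7-methoxy-2-{3-methoxy-4-[(triisopropylsilyl)oxy]phenyl}-3-{[(triisopropylsilyl)oxy]methyl}-2,3-dihydro-1-benzofuran | Brc1cc(OC)c2c(c1)[C@@H](CO[Si](C(C)C)(C(C)C)C(C)C)[C@H](c1ccc(O[Si](C(C)C)(C(C)C)C(C)C)c(OC)c1)O2 | intermediate
12 | 5-lithio analogue of 11 (aryllithium) | [Li]c1cc(OC)c2c(c1)[C@@H](CO[Si](C(C)C)(C(C)C)C(C)C)[C@H](c1ccc(O[Si](C(C)C)(C(C)C)C(C)C)c(OC)c1)O2 | intermediate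
13 | (2R,3S)-7-methoxy-2-{3-methoxy-4-[(triisopropylsilyl)oxy]phenyl}-3-{[(triisopropylsilyl)oxy]methyl}-2,3-dihydro-1-benzofuran-5-carbaldehyde | O=Cc1cc(OC)c2c(c1)[C@@H](CO[Si](C(C)C)(C(C)C)C(C)C)[C@H](c1ccc(O[Si](C(C)C)(C(C)C)C(C)C)c(OC)c1)O2 | intermediate
14 | [(2R,3S)-7-methoxy-2-{3-methoxy-4-[(triisopropylsilyl)oxy]phenyl}-3-{[(triisopropylsilyl)oxy]methyl}-2,3-dihydro-1-benzofuran-5-yl]methanol | OCc1cc(OC)c2c(c1)[C@@H](CO[Si](C(C)C)(C(C)C)C(C)C)[C@H](c1ccc(O[Si](C(C)C)(C(C)C)C(C)C)c(OC)c1)O2 | intermediate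
15 | (2R,3S)-5-(bromomethyl)-7-methoxy-2-{3-methoxy-4-[(triisopropylsilyl)oxy]phenyl}-3-{[(triisopropylsilyl)oxy]methyl}-2,3-dihydro-1-benzofuran (fragment 1) | BrCc1cc(OC)c2c(c1)[C@@H](CO[Si](C(C)C)(C(C)C)C(C)C)[C@H](c1ccc(O[Si](C(C)C)(C(C)C)C(C)C)c(OC)c1)O2 | intermediate
16 | 3-bromo-4-hydroxy-5-methoxybenzaldehyde (5-bromovanillin) | COc1cc(C=O)cc(Br)c1O | starting material
17 | 4-(benzyloxy)-3-bromo-5-methoxybenzaldehyde | COc1cc(C=O)cc(Br)c1OCc1ccccc1 | intermediate
18 | dimethyl succinate | COC(=O)CCC(=O)OC | starting material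
19 | (3E)-4-[4-(benzyloxy)-3-bromo-5-methoxyphenyl]-3-(methoxycarbonyl)but-3-enoic acid | COC(=O)/C(CC(=O)O)=C/c1cc(Br)c(OCc2ccccc2)c(OC)c1 | intermediate
20 | (3S)-4-[4-(benzyloxy)-3-bromo-5-methoxyphenyl]-3-(methoxycarbonyl)butanoic acid | COc1cc(C[C@@H](CC(=O)O)C(=O)OC)cc(Br)c1OCc1ccccc1 | intermediate
21 | (3S)-4-[4-(benzyloxy)-3-bromo-5-methoxyphenyl]-3-(hydroxymethyl)butanoic acid | COc1cc(C[C@@H](CC(=O)O)CO)cc(Br)c1OCc1ccccc1 | intermediate
22 | (4S)-4-{[4-(benzyloxy)-3-bromo-5-methoxyphenyl]methyl}oxolan-2-one | COc1cc(C[C@@H]2COC(=O)C2)cc(Br)c1OCc1ccccc1 | intermediate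
23 | tert-butyl 2-[2-(benzyloxy)-3-methoxy-5-{[(3S)-5-oxooxolan-3-yl]methyl}phenyl]acetate | COc1cc(C[C@@H]2COC(=O)C2)cc(CC(=O)OC(C)(C)C)c1OCc1ccccc1 | intermediate
24 | 2-[2-(benzyloxy)-3-methoxy-5-{[(3S)-5-oxooxolan-3-yl]methyl}phenyl]acetic acid | COc1cc(C[C@@H]2COC(=O)C2)cc(CC(=O)O)c1OCc1ccccc1 | intermediate
25 | (4S)-4-benzyl-1,3-oxazolidin-2-one | O=C1N[C@@H](Cc2ccccc2)CO1 | starting material
26 | mixed anhydride of 24 with pivalic acid | COc1cc(C[C@@H]2COC(=O)C2)cc(CC(=O)OC(=O)C(C)(C)C)c1OCc1ccccc1 | intermediate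
27 | (4S)-4-benzyl-3-{2-[2-(benzyloxy)-3-methoxy-5-{[(3S)-5-oxooxolan-3-yl]methyl}phenyl]acetyl}-1,3-oxazolidin-2-one | COc1cc(C[C@@H]2COC(=O)C2)cc(CC(=O)N2C(=O)OC[C@@H]2Cc2ccccc2)c1OCc1ccccc1 | intermediate
28 | 4-(benzyloxy)-3-methoxybenzaldehyde | COc1cc(C=O)ccc1OCc1ccccc1 | starting material
29 | (4S)-4-benzyl-3-[(2R,3S)-3-[4-(benzyloxy)-3-methoxyphenyl]-2-[2-(benzyloxy)-3-methoxy-5-{[(3S)-5-oxooxolan-3-yl]methyl}phenyl]-3-[(trimethylsilyl)oxy]propanoyl]-1,3-oxazolidin-2-one | COc1cc([C@@H](O[Si](C)(C)C)[C@H](C(=O)N2C(=O)OC[C@@H]2Cc2ccccc2)c2cc(C[C@@H]3COC(=O)C3)cc(OC)c2OCc2ccccc2)ccc1OCc1ccccc1 | intermediate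
30 | (4S)-4-({4-(benzyloxy)-3-[(1S,2S)-1-[4-(benzyloxy)-3-methoxyphenyl]-3-hydroxy-1-[(trimethylsilyl)oxy]propan-2-yl]-5-methoxyphenyl}methyl)oxolan-2-one | COc1cc([C@@H](O[Si](C)(C)C)[C@H](CO)c2cc(C[C@@H]3COC(=O)C3)cc(OC)c2OCc2ccccc2)ccc1OCc1ccccc1 | intermediate
31 | (4S)-4-({4-(benzyloxy)-3-[(1S,2S)-1-[4-(benzyloxy)-3-methoxyphenyl]-1,3-dihydroxypropan-2-yl]-5-methoxyphenyl}methyl)oxolan-2-one | COc1cc([C@@H](O)[C@H](CO)c2cc(C[C@@H]3COC(=O)C3)cc(OC)c2OCc2ccccc2)ccc1OCc1ccccc1 | intermediate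
32 | (4S)-4-({4-(benzyloxy)-3-[(1S,2S)-1-[4-(benzyloxy)-3-methoxyphenyl]-1,3-bis[(tert-butyldimethylsilyl)oxy]propan-2-yl]-5-methoxyphenyl}methyl)oxolan-2-one (fragment 2) | COc1cc([C@@H](O[Si](C)(C)C(C)(C)C)[C@H](CO[Si](C)(C)C(C)(C)C)c2cc(C[C@@H]3COC(=O)C3)cc(OC)c2OCc2ccccc2)ccc1OCc1ccccc1 | intermediate
33 | lithium enolate of 32 | COc1cc([C@@H](O[Si](C)(C)C(C)(C)C)[C@H](CO[Si](C)(C)C(C)(C)C)c2cc(C[C@@H]3COC(O[Li])=C3)cc(OC)c2OCc2ccccc2)ccc1OCc1ccccc1 | intermediate
34 | (3S,4S)-4-({4-(benzyloxy)-3-[(1S,2S)-1-[4-(benzyloxy)-3-methoxyphenyl]-1,3-bis[(tert-butyldimethylsilyl)oxy]propan-2-yl]-5-methoxyphenyl}methyl)-3-{[(2R,3S)-7-methoxy-2-{3-methoxy-4-[(triisopropylsilyl)oxy]phenyl}-3-{[(triisopropylsilyl)oxy]methyl}-2,3-dihydro-1-benzofuran-5-yl]methyl}oxolan-2-one | COc1cc([C@@H](O[Si](C)(C)C(C)(C)C)[C@H](CO[Si](C)(C)C(C)(C)C)c2cc(C[C@@H]3COC(=O)[C@H]3Cc3cc(OC)c4c(c3)[C@@H](CO[Si](C(C)C)(C(C)C)C(C)C)[C@H](c3ccc(O[Si](C(C)C)(C(C)C)C(C)C)c(OC)c3)O4)cc(OC)c2OCc2ccccc2)ccc1OCc1ccccc1 | intermediate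
35 | (3S,4S)-4-({4-(benzyloxy)-3-[(1S,2S)-1-[4-(benzyloxy)-3-methoxyphenyl]-1,3-dihydroxypropan-2-yl]-5-methoxyphenyl}methyl)-3-{[(2R,3S)-2-(4-hydroxy-3-methoxyphenyl)-3-(hydroxymethyl)-7-methoxy-2,3-dihydro-1-benzofuran-5-yl]methyl}oxolan-2-one | COc1cc([C@@H](O)[C@H](CO)c2cc(C[C@@H]3COC(=O)[C@H]3Cc3cc(OC)c4c(c3)[C@@H](CO)[C@H](c3ccc(O)c(OC)c3)O4)cc(OC)c2OCc2ccccc2)ccc1OCc1ccccc1 | intermediate
36 | (3S,4S)-4-({3-[(1S,2S)-1,3-dihydroxy-1-(4-hydroxy-3-methoxyphenyl)propan-2-yl]-4-hydroxy-5-methoxyphenyl}methyl)-3-{[(2R,3S)-2-(4-hydroxy-3-methoxyphenyl)-3-(hydroxymethyl)-7-methoxy-2,3-dihydro-1-benzofuran-5-yl]methyl}oxolan-2-one (CNP0199264.1) | COc1cc([C@@H](O)[C@H](CO)c2cc(C[C@@H]3COC(=O)[C@H]3Cc3cc(OC)c4c(c3)[C@@H](CO)[C@H](c3ccc(O)c(OC)c3)O4)cc(OC)c2O)ccc1O | target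

**Step count and risks**

Total step count: 22. Longest linear sequence: 13 steps (16 → 36, steps 10–22); the fragment 1 branch has 8 linear steps from 1 before the union, plus step 3 as a one-step side branch.

The three steps most likely to fail:

1. Step 5 (key step). The C2 aryl group may migrate instead of C4a, or oxidative dehydrogenation to the flavone may compete, or acid-mediated opening and reclosure of the pyranone may erode the C2 configuration before the shift. The fallback keeps the ring contraction but runs it through a carbene instead of an iodonium species. It sets out from 7: condensation with Me2NCH(OMe)2 in toluene at 90 °C should give (2S,3E)-6-bromo-3-[(dimethylamino)methylidene]-8-methoxy-2-[3-methoxy-4-(pivaloyloxy)phenyl]chroman-4-one F1 (the descriptor changes by priority only). Diazo transfer with tosyl azide in CH2Cl2 should then give the (2S)-3-diazoflavanone F2. Irradiation at 365 nm in MeOH triggers the Wolff rearrangement, C4a migrating to the carbene carbon C3, and methanol adds to the ring-contracted ketene to give mainly the cis ester methyl (2R,3S)-5-bromo-7-methoxy-2-[3-methoxy-4-(pivaloyloxy)phenyl]-2,3-dihydro-1-benzofuran-3-carboxylate F3. Catalytic DBU in CH2Cl2 equilibrates this to the trans ester, and the sequence comes back to the route at 9.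

2. Step 17. Soft enolisation of the hindered, ortho-substituted arylacetyl imide may be slow, the silylated aldolate may revert, or the anti and facial selectivity may be eroded. The fallback replaces the aldol by an allylboration; it sets out from 22 and comes back at 31, so steps 14–18 are bypassed. Suzuki–Miyaura coupling of 22 with (E)-3-(4,4,5,5-tetramethyl-1,3,2-dioxaborolan-2-yl)prop-2-en-1-ol (Pd(dppf)Cl2, K3PO4, dioxane/H2O) should give the cinnamyl alcohol F4. Palladium-catalysed borylation of the allylic alcohol with B2pin2 ([Pd(MeCN)4](BF4)2, DMSO/MeOH) should give the (E)-cinnamylboronate F5. Allylboration of aldehyde 28 catalysed by the chiral phosphoric acid (S)-TRIP, through a closed chair transition state, should give the anti homoallylic alcohol F6. Lemieux–Johnson cleavage of the vinyl group (OsO4 cat., NaIO4, 2,6-lutidine) followed by NaBH4 then gives 31.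

3. Step 18. Hydride may attack the γ-lactone in competition with the imide, or the silyl ether may hydrolyse and the free aldol revert before the imide is reduced. The fallback sets out from 29: LiOH/H2O2 (THF/H2O, 0 °C) cleaves the auxiliary hydrolytically (the silyl ether is lost, and any opened lactone recloses on acidification) to give the β-hydroxy acid F7. BH3·SMe2 (THF, 0 °C) reduces the carboxylic acid much faster than the lactone, and the sequence comes back to the route at 31.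

Further compounds
F1 | step 5 | (2S,3E)-6-bromo-3-[(dimethylamino)methylidene]-8-methoxy-2-[3-methoxy-4-(pivaloyloxy)phenyl]chroman-4-one | O=C1/C(=C/N(C)C)[C@H](c2ccc(OC(=O)C(C)(C)C)c(OC)c2)Oc2c(OC)cc(Br)cc21
F2 | step 5 | (2S)-6-bromo-3-diazo-8-methoxy-2-[3-methoxy-4-(pivaloyloxy)phenyl]chroman-4-one | O=C1C(=[N+]=[N-])[C@H](c2ccc(OC(=O)C(C)(C)C)c(OC)c2)Oc2c(OC)cc(Br)cc21
F3 | step 5 | methyl (2R,3S)-5-bromo-7-methoxy-2-[3-methoxy-4-(pivaloyloxy)phenyl]-2,3-dihydro-1-benzofuran-3-carboxylate (cis) | Brc1cc(OC)c2c(c1)[C@H](C(=O)OC)[C@H](c1ccc(OC(=O)C(C)(C)C)c(OC)c1)O2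
F4 | step 17 | (4S)-4-({4-(benzyloxy)-3-[(1E)-3-hydroxyprop-1-en-1-yl]-5-methoxyphenyl}methyl)oxolan-2-one | COc1cc(C[C@@H]2COC(=O)C2)cc(/C=C/CO)c1OCc1ccccc1
F5 | step 17 | (4S)-4-({4-(benzyloxy)-3-methoxy-5-[(1E)-3-(4,4,5,5-tetramethyl-1,3,2-dioxaborolan-2-yl)prop-1-en-1-yl]phenyl}methyl)oxolan-2-one | COc1cc(C[C@@H]2COC(=O)C2)cc(/C=C/CB2OC(C)(C)C(C)(C)O2)c1OCc1ccccc1
F6 | step 17 | (4S)-4-({4-(benzyloxy)-3-[(1S,2R)-1-[4-(benzyloxy)-3-methoxyphenyl]-1-hydroxybut-3-en-2-yl]-5-methoxyphenyl}methyl)oxolan-2-one | COc1cc([C@@H](O)[C@H](C=C)c2cc(C[C@@H]3COC(=O)C3)cc(OC)c2OCc2ccccc2)ccc1OCc1ccccc1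
F7 | step 18 | (2R,3S)-3-[4-(benzyloxy)-3-methoxyphenyl]-2-[2-(benzyloxy)-3-methoxy-5-{[(3S)-5-oxooxolan-3-yl]methyl}phenyl]-3-hydroxypropanoic acid | COc1cc([C@@H](O)[C@H](C(=O)O)c2cc(C[C@@H]3COC(=O)C3)cc(OC)c2OCc2ccccc2)ccc1OCc1ccccc1
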